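**Retrosynthetic overview**
1. The last step joins linoleic acid to the (E)-allylic methyl carbonate of the C17 enediyne epoxide by a branched-selective asymmetric allylic esterification. This forms the C3–O bond, sets C3 and creates the vinyl group.
2. The C7–C8 bond comes from a lithium diynide (from a TMS-capped enediyne) and the triflate of (2R,3R)-2,3-epoxydecan-1-ol.
3. The conjugated diyne is made by a Fritsch–Buttenberg–Wiechell 1,2-shift in the lithium carbenoid of a dibromoolefin. Its enynone comes from a cross-metathesis Weinreb amide and TMS-acetylene; CBr4 supplies C5.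
4. Dec-2-yn-1-ol (propargyl alcohol + 1-bromoheptane) is used twice: LiAlH4 then Sharpless epoxidation gives the epoxy alcohol; acetylene zipper then oxidation gives dec-9-ynoic acid. The acid, an oct-2-ynyl tosylate (hept-1-yne + CH2O) and Lindlar reduction give linoleic acid.
5. Ring order: the oxirane is the only ring. It is closed in the Sharpless step and carried unchanged.

Assumption: the SMILES is read literally, so C3 is S and the oxirane is (9R,10R), i.e. trans-disubstituted.

**Step 1**
Reactants: 1 prop-2-yn-1-ol; 2 1-bromoheptane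
Product: 3 dec-2-yn-1-ol
Conditions: 1, n-BuLi (2.1 equiv), THF/DMPU, −78 → −20 °C; 2, → rt; H2O
Reagents that add atoms: none
Why: double deprotonation gives the alkoxide–acetylide dianion, and only its acetylide carbon is alkylated by the primary bromide (acetylide SN2 alkylation).

**Step 2**
Reactants: 3 dec-2-yn-1-ol
Product: 4 (2E)-dec-2-en-1-ol
Conditions: LiAlH4, THF, reflux; H2O/NaOH work-up
Reagents that add atoms: none
Why: alkoxide-directed trans-hydroalumination of the propargylic alcohol followed by protonolysis gives only the E-allylic alcohol.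

**Step 3**
Reactants: 4 (2E)-dec-2-en-1-ol
Product: 5 [(2R,3R)-3-heptyloxiran-2-yl]methanol
Conditions: Ti(OiPr)4 (5 mol%), D-(−)-diisopropyl tartrate (6 mol%), t-BuOOH (2 equiv), 4 Å MS, CH2Cl2, −20 °C
Reagents that add atoms: tert-butyl hydroperoxide, CC(C)(C)OO
Why: Sharpless asymmetric epoxidation, in which the D-(−)-tartrate titanium complex delivers oxygen to the alkene face that gives the (2R,3R)-epoxy alcohol (trans from the E-alkene, typically ≥94% ee), so both oxirane stereocentres are set here.

**Step 4**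
Reactants: 3 dec-2-yn-1-ol
Product: 6 dec-9-yn-1-ol
Conditions: KH, H2N(CH2)3NH2, 0 °C → rt; H2O
Reagents that add atoms: none
Why: acetylene zipper isomerisation, in which potassium 3-aminopropylamide moves the triple bond along the chain by propargyl–allenyl proton shifts until irreversible terminal acetylide formation stops it at the chain end.

**Step 5**
Reactants: 6 dec-9-yn-1-ol
Product: 7 dec-9-ynoic acid
Conditions: TEMPO (20 mol%), PhI(OAc)2 (2.2 equiv), MeCN/H2O 1:1, rt
Reagents that add atoms: water, O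
Why: oxoammonium (TEMPO) oxidation takes the primary alcohol through the aldehyde hydrate to the acid and leaves the terminal alkyne untouched.

**Step 6**
Reactants: 8 hept-1-yne
Product: 10 oct-2-yn-1-yl 4-methylbenzenesulfonate, via lithium oct-2-yn-1-olate 9 (not isolated)
Conditions: n-BuLi, THF, −78 °C; (CH2O)n, → rt; TsCl, −20 → 0 °C
Reagents that add atoms: formaldehyde (as paraformaldehyde), C=O; 4-methylbenzenesulfonyl chloride, Cc1ccc(cc1)S(=O)(=O)Cl
Why: the lithium acetylide adds to formaldehyde and the lithium alkoxide formed is sulfonylated in the same flask (hydroxymethylation followed by O-tosylation).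

**Step 7**
Reactants: 7 dec-9-ynoic acid; 10 oct-2-yn-1-yl 4-methylbenzenesulfonate
Product: 11 octadeca-9,12-diynoic acid
Conditions: 7, EtMgBr (2.1 equiv), THF, 0 °C → rt; CuCl (10 mol%); 10, rt → 40 °C; aq. HCl
Reagents that add atoms: none
Why: copper-catalysed coupling of an alkynyl Grignard reagent with a propargylic sulfonate gives the skipped diyne by SN2 attack, the bromomagnesium carboxylate of the dianion being too poor a nucleophile to compete.

**Step 8**
Reactants: 11 octadeca-9,12-diynoic acid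
Product: 12 (9Z,12Z)-octadeca-9,12-dienoic acid (linoleic acid)
Conditions: H2 (1 atm), Pd/CaCO3–Pb(OAc)2 (Lindlar catalyst), quinoline, EtOAc, rt
Reagents that add atoms: none
Why: Lindlar semihydrogenation adds H2 syn to each triple bond and stops at the alkene, giving both Z-double bonds.

**Step 9**
Reactants: 13 tert-butyl(dimethyl)(prop-2-en-1-yloxy)silane; 14 N-methoxy-N-methylprop-2-enamide
Product: 15 (2E)-4-{[tert-butyl(dimethyl)silyl]oxy}-N-methoxy-N-methylbut-2-enamide
Conditions: second-generation Grubbs catalyst RuCl2(=CHPh)(PCy3)(H2IMes) (3 mol%), 13 (2 equiv), CH2Cl2, 40 °C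
Reagents that add atoms: none
Why: olefin cross-metathesis between an electron-rich terminal alkene and an electron-poor acrylamide is selective for the cross product and for the E-isomer, with loss of ethene.

**Step 10**
Reactants: 15 (2E)-4-{[tert-butyl(dimethyl)silyl]oxy}-N-methoxy-N-methylbut-2-enamide; 16 ethynyl(trimethyl)silane
Product: 17 (4E)-6-{[tert-butyl(dimethyl)silyl]oxy}-1-(trimethylsilyl)hex-4-en-1-yn-3-one
Conditions: 16, n-BuLi, THF, −78 °C; 15, −78 → −20 °C; H2O (pH 7)
Reagents that add atoms: none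
Why: Weinreb ketone synthesis, in which the lithium acetylide adds once to give a chelated tetrahedral adduct that releases the cross-conjugated enynone only on work-up, and the ketone has no enolisable or stereogenic position.

**Step 11**
Reactants: 17 (4E)-6-{[tert-butyl(dimethyl)silyl]oxy}-1-(trimethylsilyl)hex-4-en-1-yn-3-one
Product: 18 tert-butyl{[(2E)-4-(dibromomethylidene)-6-(trimethylsilyl)hex-2-en-5-yn-1-yl]oxy}dimethylsilane
Conditions: CBr4 (2 equiv), PPh3 (4 equiv), CH2Cl2, 0 °C → rt
Reagents that add atoms: carbon tetrabromide, BrC(Br)(Br)Br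
Why: Ramirez dibromoolefination (the first half of a Corey–Fuchs sequence), a Wittig reaction of the ketone with Ph3P=CBr2 made in the flask, which brings in the carbon that becomes C5.

**Step 12**
Reactants: 18 tert-butyl{[(2E)-4-(dibromomethylidene)-6-(trimethylsilyl)hex-2-en-5-yn-1-yl]oxy}dimethylsilane
Product: 20 tert-butyl(dimethyl){[(2E)-7-(trimethylsilyl)hept-2-ene-4,6-diyn-1-yl]oxy}silane, via lithium bromo carbenoid 19 (not isolated)
Conditions: n-BuLi (1.1 equiv), hexanes, −78 → −20 °C
Reagents that add atoms: none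
Why: Fritsch–Buttenberg–Wiechell rearrangement, in which Br/Li exchange gives the alkylidene carbenoid and on warming the alkynyl (or alkenyl) group shifts 1,2 to the carbenoid carbon with loss of LiBr, so the branched dibromoolefin becomes the linear conjugated diyne (both migrations give the same product, the E-alkene and silyl ether are untouched, and no stereocentre is involved).

**Step 13**
Reactants: 20 tert-butyl(dimethyl){[(2E)-7-(trimethylsilyl)hept-2-ene-4,6-diyn-1-yl]oxy}silane; 5 [(2R,3R)-3-heptyloxiran-2-yl]methanol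
Product: 23 tert-butyl({(2E)-8-[(2R,3R)-3-heptyloxiran-2-yl]oct-2-ene-4,6-diyn-1-yl}oxy)dimethylsilane, via epoxy triflate 21 (not isolated), via lithium diynide 22 (not isolated)
Conditions: 5, Tf2O, 2,6-lutidine, CH2Cl2, −78 °C (21 used cold, unpurified); 20, MeLi·LiBr (1.0 equiv), THF, 0 °C → rt; then 21, DMPU, −78 → −30 °C
Reagents that add atoms: none
Why: MeLi·LiBr cleaves the C(sp)–Si bond to the lithium diynide, which displaces the primary triflate by SN2 at CH2 far faster than it opens the oxirane, so the C7–C8 bond forms and both oxirane stereocentres are carried over unchanged.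

**Step 14**
Reactants: 23 tert-butyl({(2E)-8-[(2R,3R)-3-heptyloxiran-2-yl]oct-2-ene-4,6-diyn-1-yl}oxy)dimethylsilane
Product: 24 (2E)-8-[(2R,3R)-3-heptyloxiran-2-yl]oct-2-ene-4,6-diyn-1-ol
Conditions: Bu4NF, AcOH (1:1), THF, 0 °C → rt
Reagents that add atoms: none
Why: fluoride cleavage of the primary silyl ether, buffered with acetic acid so that the oxirane and the acidic C8 methylene are not touched.

**Step 15**
Reactants: 24 (2E)-8-[(2R,3R)-3-heptyloxiran-2-yl]oct-2-ene-4,6-diyn-1-ol
Product: 25 (2E)-8-[(2R,3R)-3-heptyloxiran-2-yl]oct-2-ene-4,6-diyn-1-yl methyl carbonate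
Conditions: ClCO2Me, pyridine, CH2Cl2, 0 °C
Reagents that add atoms: methyl chloroformate, COC(=O)Cl
Why: O-acylation of the primary allylic alcohol installs the carbonate leaving group needed for allyl ionisation.

**Step 16**
Reactants: 25 (2E)-8-[(2R,3R)-3-heptyloxiran-2-yl]oct-2-ene-4,6-diyn-1-yl methyl carbonate; 12 (9Z,12Z)-octadeca-9,12-dienoic acid
Product: 26 (3S)-8-[(2R,3R)-3-heptyloxiran-2-yl]oct-1-ene-4,6-diyn-3-yl (9Z,12Z)-octadeca-9,12-dienoate
Conditions: [Ir(cod)Cl]2 (2 mol%), (Sa,Sc,Sc)-O,O′-(1,1′-binaphthalene-2,2′-diyl) N,N-bis(1-phenylethyl)phosphoramidite (4 mol%, preactivated with n-PrNH2), 12 (1.3 equiv), Cs2CO3 (10 mol%), THF, 25 °C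
Reagents that add atoms: none
Why: Proposed new method: branched- and enantioselective allylic esterification of a 1,3-diynyl-substituted allyl carbonate with a polyunsaturated fatty acid, in which the cyclometalated monovalent iridium–phosphoramidite complex ionises the carbonate (CO2 and methoxide leave, methoxide deprotonates 12) and the carboxylate attacks the trivalent iridium allyl complex from outside at the diynyl-bearing terminus on the face fixed by the ligand, setting C3 as S and creating the vinyl group; the closest known reaction type is the iridium/phosphoramidite-catalysed enantioselective allylic esterification of aryl- and alkyl-substituted allyl carbonates with carboxylates, and the ligand enantiomer is the one expected to give (S)-1-arylallyl esters there (the sense is checked on 25 with acetate first, and the antipodal ligand is used if it is reversed).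

**Compound list**
1 | prop-2-yn-1-ol | C#CCO | starting material
2 | 1-bromoheptane | CCCCCCCBr | starting material
3 | dec-2-yn-1-ol | CCCCCCCC#CCO | intermediate
4 | (2E)-dec-2-en-1-ol | CCCCCCC/C=C/CO | intermediate
5 | [(2R,3R)-3-heptyloxiran-2-yl]methanol | OC[C@H]1O[C@@H]1CCCCCCC | intermediate
6 | dec-9-yn-1-ol | C#CCCCCCCCCO | intermediate
7 | dec-9-ynoic acid | C#CCCCCCCCC(=O)O | intermediate
8 | hept-1-yne | CCCCCC#C | starting material
9 | lithium oct-2-yn-1-olate | CCCCCC#CC[O-].[Li+] | intermediate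
10 | oct-2-yn-1-yl 4-methylbenzenesulfonate | CCCCCC#CCOS(=O)(=O)c1ccc(C)cc1 | intermediate
11 | octadeca-9,12-diynoic acid | CCCCCC#CCC#CCCCCCCCC(=O)O | intermediate
12 | (9Z,12Z)-octadeca-9,12-dienoic acid (linoleic acid) | CCCCC/C=C\C/C=C\CCCCCCCC(=O)O | intermediate
13 | tert-butyl(dimethyl)(prop-2-en-1-yloxy)silane (allyl alcohol TBS ether) | C=CCO[Si](C)(C)C(C)(C)C | starting material
14 | N-methoxy-N-methylprop-2-enamide | C=CC(=O)N(C)OC | starting material
15 | (2E)-4-{[tert-butyl(dimethyl)silyl]oxy}-N-methoxy-N-methylbut-2-enamide | CON(C)C(=O)/C=C/CO[Si](C)(C)C(C)(C)C | intermediate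
16 | ethynyl(trimethyl)silane | C#C[Si](C)(C)C | starting material
17 | (4E)-6-{[tert-butyl(dimethyl)silyl]oxy}-1-(trimethylsilyl)hex-4-en-1-yn-3-one | C[Si](C)(C)C#CC(=O)/C=C/CO[Si](C)(C)C(C)(C)C | intermediate
18 | tert-butyl{[(2E)-4-(dibromomethylidene)-6-(trimethylsilyl)hex-2-en-5-yn-1-yl]oxy}dimethylsilane | C[Si](C)(C)C#CC(=C(Br)Br)/C=C/CO[Si](C)(C)C(C)(C)C | intermediate
19 | {(3E)-1-bromo-5-{[tert-butyl(dimethyl)silyl]oxy}-2-[(trimethylsilyl)ethynyl]penta-1,3-dien-1-yl}lithium (lithium bromo carbenoid) | C[Si](C)(C)C#CC(=C([Li])Br)/C=C/CO[Si](C)(C)C(C)(C)C | intermediate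
20 | tert-butyl(dimethyl){[(2E)-7-(trimethylsilyl)hept-2-ene-4,6-diyn-1-yl]oxy}silane | C[Si](C)(C)C#CC#C/C=C/CO[Si](C)(C)C(C)(C)C | intermediate
21 | [(2R,3R)-3-heptyloxiran-2-yl]methyl trifluoromethanesulfonate (epoxy triflate) | FC(F)(F)S(=O)(=O)OC[C@H]1O[C@@H]1CCCCCCC | intermediate
22 | {(5E)-7-{[tert-butyl(dimethyl)silyl]oxy}hept-5-ene-1,3-diyn-1-yl}lithium (lithium diynide) | [Li]C#CC#C/C=C/CO[Si](C)(C)C(C)(C)C | intermediate
23 | tert-butyl({(2E)-8-[(2R,3R)-3-heptyloxiran-2-yl]oct-2-ene-4,6-diyn-1-yl}oxy)dimethylsilane | CC(C)(C)[Si](C)(C)OC/C=C/C#CC#CC[C@H]1O[C@@H]1CCCCCCC | intermediate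
24 | (2E)-8-[(2R,3R)-3-heptyloxiran-2-yl]oct-2-ene-4,6-diyn-1-ol | OC/C=C/C#CC#CC[C@H]1O[C@@H]1CCCCCCC | intermediate
25 | (2E)-8-[(2R,3R)-3-heptyloxiran-2-yl]oct-2-ene-4,6-diyn-1-yl methyl carbonate | COC(=O)OC/C=C/C#CC#CC[C@H]1O[C@@H]1CCCCCCC | intermediate
26 | (3S)-8-[(2R,3R)-3-heptyloxiran-2-yl]oct-1-ene-4,6-diyn-3-yl (9Z,12Z)-octadeca-9,12-dienoate | C=C[C@@H](C#CC#CC[C@H]1O[C@@H]1CCCCCCC)OC(=O)CCCCCCC/C=C\C/C=C\CCCCC | target

**Step count**
Total: 16 steps. Longest linear sequence: 8 steps (13/14 → 15 → 17 → 18 → 20 → 23 → 24 → 25 → 26).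

**Three steps most likely to fail**

Step 16 (proposed new step). The risks are attack at the unsubstituted terminus giving the linear ester, re-ionisation of the doubly activated product, and coordination of the diyne to iridium. The fallback uses only known reactions and sets out from allylic alcohol 24. Sharpless epoxidation (Ti(OiPr)4, D-(−)-diethyl tartrate, t-BuOOH, CH2Cl2, −20 °C) gives the bis-epoxy alcohol [(2R,3R)-3-{5-[(2R,3R)-3-heptyloxiran-2-yl]penta-1,3-diyn-1-yl}oxiran-2-yl]methanol F1. I2, PPh3 and imidazole convert it into the epoxy iodide (2R,3R)-2-heptyl-3-{5-[(2R,3S)-3-(iodomethyl)oxiran-2-yl]penta-2,4-diyn-1-yl}oxirane F2. Zinc dust in EtOH opens the iodo-epoxide reductively, without touching the C3–O bond, to the vinyl carbinol (3S)-8-[(2R,3R)-3-heptyloxiran-2-yl]oct-1-ene-4,6-diyn-3-ol F3. Esterification of F3 with 12 (DCC, DMAP, CH2Cl2, 0 °C) comes back to the route at 26.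

Step 13. The diynide is a weak nucleophile, and MeLi or the diynide may attack the triflate or oxirane unselectively. The fallback changes the order of bond formation and sets out from 5. Its triflate 21 is displaced by LiC≡CSiMe3 (THF/DMPU, −78 °C) to give the silyl alkyne {3-[(2R,3R)-3-heptyloxiran-2-yl]prop-1-yn-1-yl}trimethylsilane F4. K2CO3/MeOH frees the terminal alkyne (2R,3R)-2-heptyl-3-(prop-2-yn-1-yl)oxirane F5. Its lithium acetylide is acylated by Weinreb amide 15 to the ynone (2E)-1-{[tert-butyl(dimethyl)silyl]oxy}-7-[(2R,3R)-3-heptyloxiran-2-yl]hept-2-en-5-yn-4-one F6. CBr4/PPh3 gives the dibromoolefin tert-butyl({(2E)-4-(dibromomethylidene)-7-[(2R,3R)-3-heptyloxiran-2-yl]hept-2-en-5-yn-1-yl}oxy)dimethylsilane F7. The same carbenoid 1,2-shift (n-BuLi, hexanes, −78 → −20 °C) then comes back to the route at 23.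

Step 11. The cross-conjugated ketone is a sluggish Wittig partner, and PPh3 can add in conjugate fashion. The fallback drops the dibromoolefin and the lithium carbenoid and sets out from 17. Lithiated trimethylsilyldiazomethane (THF, −78 °C → rt) gives, by diazo-Peterson olefination, the diazoalkene tert-butyl{[(2E)-4-(diazomethylidene)-6-(trimethylsilyl)hex-2-en-5-yn-1-yl]oxy}dimethylsilane F8, which is not isolated. It loses N2 to the free alkylidene carbene, and the same 1,2-shift comes back to the route at 20 in one operation.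

**Further compounds**
F1 | step 16 | [(2R,3R)-3-{5-[(2R,3R)-3-heptyloxiran-2-yl]penta-1,3-diyn-1-yl}oxiran-2-yl]methanol | OC[C@H]1O[C@@H]1C#CC#CC[C@H]2O[C@@H]2CCCCCCC
F2 | step 16 | (2R,3R)-2-heptyl-3-{5-[(2R,3S)-3-(iodomethyl)oxiran-2-yl]penta-2,4-diyn-1-yl}oxirane | IC[C@H]1O[C@@H]1C#CC#CC[C@H]2O[C@@H]2CCCCCCC
F3 | step 16 | (3S)-8-[(2R,3R)-3-heptyloxiran-2-yl]oct-1-ene-4,6-diyn-3-ol | C=C[C@@H](C#CC#CC[C@H]1O[C@@H]1CCCCCCC)O
F4 | step 13 | {3-[(2R,3R)-3-heptyloxiran-2-yl]prop-1-yn-1-yl}trimethylsilane | C[Si](C)(C)C#CC[C@H]1O[C@@H]1CCCCCCC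
F5 | step 13 | (2R,3R)-2-heptyl-3-(prop-2-yn-1-yl)oxirane | C#CC[C@H]1O[C@@H]1CCCCCCC
F6 | step 13 | (2E)-1-{[tert-butyl(dimethyl)silyl]oxy}-7-[(2R,3R)-3-heptyloxiran-2-yl]hept-2-en-5-yn-4-one | CC(C)(C)[Si](C)(C)OC/C=C/C(=O)C#CC[C@H]1O[C@@H]1CCCCCCC
F7 | step 13 | tert-butyl({(2E)-4-(dibromomethylidene)-7-[(2R,3R)-3-heptyloxiran-2-yl]hept-2-en-5-yn-1-yl}oxy)dimethylsilane | CC(C)(C)[Si](C)(C)OC/C=C/C(=C(Br)Br)C#CC[C@H]1O[C@@H]1CCCCCCC
F8 | step 11 | tert-butyl{[(2E)-4-(diazomethylidene)-6-(trimethylsilyl)hex-2-en-5-yn-1-yl]oxy}dimethylsilane | C[Si](C)(C)C#CC(=C=[N+]=[N-])/C=C/CO[Si](C)(C)C(C)(C)C
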